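The runs stem from a simulated flask on assumed constants, and the scatter is random.

The kineticist at the board follows one molecule of electrophile and asks for its chance of leaving in each hour. The run below is the flask itself, followed so far.

| flask | electrophile | nucleophile | free base | protic impurity | remark | time |
|---|---|---|---|---|---|---|
| delta | 0.50 M | 1.25 M | 0.55 M | 0.25 M | the very flask that is asked about, followed so far |  |
| flask | 0.50 M | 1.25 M | 0.550 M | 0.250 M |  | 15 h |

delta run (percent of the electrophile charged)

| time / h | electrophile / % | target / % |
|---|---|---|
| 0.417 | 96.9 | 1.1 |
| 0.833 | 94.5 | 2.3 |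
| 1.33 | 92.8 | 4.4 |
| 1.50 | 91.2 | 3.7 |
| 2.00 | 89.2 | 6.1 |
| 2.50 | 85.6 | 6.1 |
| 3.00 | 82.6 | 7.7 |

(readings scatter by 0.5 percentage points)

* part of the electrophile that has reacted at 15 h
* share of the unused nucleophile that is free and not bound as protonated nucleophile, at 15 h

- the earlier runs do not show how much of nucleophile is bound; that part of a forecast is a guess

With 82.6% of the charge left at 3.00 h, she reads 0.0637 h⁻¹. This is the leaving constant, the natural logarithm of charge over remainder, divided by time, which is the usual pseudo-first-order constant. At 1.50 h the readings give 0.0614 h⁻¹, a little less, so she sees no fall so far. Held to 15 h, her constant leaves 61.5% of the electrophile reacted.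

The process chemist looks at the fork instead. At 3.00 h a leaving molecule has a chance of 44.3% of showing up as target, so 55.7% go elsewhere, and he takes that branch to be the protic impurity. On her figure this would cost 68.6% of the impurity's charge, so he expects that branch, and with it her constant, to sink. My own number is hers, and it differs from the forecast.

The forecast sides with him, with 55% reacted (47% to 64%) on the ground that the impurity is “used up noticeably”, and 91% of the unused nucleophile free (75% to 99%). The flask gives 60.6% reacted and 91.8% free.

    electrophile + protic impurity → quenched substrate (k = 0.00171 L mol⁻¹ min⁻¹)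
    acid set free + free base ⇌ salt of the base, settled at all times (K = 2720 L mol⁻¹)
    electrophile + nucleophile → acid set free + target (k = 4.40 × 10⁻⁴ L mol⁻¹ min⁻¹)
    electrophile + target → side product (k = 0.00362 L mol⁻¹ min⁻¹)
    electrophile → decomposition product (k = 3.86 × 10⁻⁶ min⁻¹)
    nucleophile + acid set free ⇌ protonated nucleophile, settled at all times (K = 2200 L mol⁻¹)

Over the whole run this flask's leaving constant is 0.0620 h⁻¹, beside her 0.0637 h⁻¹. The neighbouring flask carries 1.0 M of protic impurity, so the same reckoning scales his branch by the charge and keeps the target branch. That gives 0.170 h⁻¹ and 92.2% reacted. The neighbouring flask gives 84.5%, a constant of 0.124 h⁻¹, lower than the scaled one. Quenched substrate in that neighbouring flask reaches 57.8% of the electrophile charged.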